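All runs come from a simulation for an exercise; the scatter is artificial.

The closed, stirred vessel starts with both substrates as a racemate and the solid reagent undissolved.

the same everywhere: left-handed substrate 0.17 M; right-handed substrate 0.17 M
- oak: solid reagent 0.59 M; run made earlier
- maple: solid reagent 0.94 M; run made earlier
- noon: solid reagent 0.425 M; time 50 h
- winter: solid reagent 0.425 M; time 200 h

- oak (time / h: left-handed product / %, right-handed product / %): 1.50: 1.3, 1.2; 5.00: 7.2, 3.3; 8.00: 11.4, 5.3; 12.0: 16.6, 8.4; 20.0: 28.7, 13.6; 25.0: 33.2, 17.7; 30.0: 37.6, 21.3
- maple (time / h: left-handed product / %, right-handed product / %): 1.50: 0.7, 0.8; 5.00: 6.8, 2.5; 8.00: 11.8, 5.6; 12.0: 16.9, 8.4; 20.0: 28.0, 14.2; 25.0: 33.2, 18.3; 30.0: 37.4, 21.4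

(readings scatter by 0.5 percentage points)

- partner is single-handed; left-handed substrate and right-handed substrate are mirror images of each other, charged as a racemate, each of them at the stated concentration
- as a solid, counted per litre of solution: solid reagent
- the numbers in the tables scatter with a standard deviation of 0.5 percentage points
- at the start none of the solid reagent is in solution
- an excess is the difference of the two amounts in percent of their sum
- an excess is below zero if the other one leads
- the handed part of partner does not stay in what it makes, so the products of the two hands are mirror images too

1. which of the two ends with the higher excess of left-handed product over right-handed product in the product ("neither" if they lie within 2 percentage points) (noon / winter / neither)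
2. excess of left-handed product over right-handed product in the product at the end, noon
3. excess of left-handed product over right-handed product in the product at the end, winter

Oak and maple, with different solid loadings, read alike within the scatter: at 30.0 h oak shows 37.6% and 21.3%, maple 37.4% and 21.4%.

Two ways measure how much faster the left-handed substrate reacts. The plain product ratio in oak gives 2.15 at 8.00 h but 1.77 at 30.0 h. The logarithmic way gives 2.51 at 30.0 h: this is the selectivity factor s, the logarithm of the fraction of left-handed substrate remaining over that of the right-handed substrate. They part because the plain ratio ignores depletion: by 30.0 h the oak readings leave the left-handed substrate a fraction 0.248, less than the right-handed 0.574. Putting the mean fractions remaining back into the earlier ratio raises it to 2.30, near s, given that a reading of 5.3% carries 0.5 percentage points.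

The reckoning here takes the right-handed substrate as pseudo-first-order, with one partner per substrate and a charge of 1.25 equivalents of solid reagent on both substrates together. Noon then keeps a right-handed fraction of 0.396 and a left-handed fraction of 0.0979, an excess of 19.8%. Winter comes to 0.0247 and an excess of 1.25%. The forecast chooses noon too, with 16% for noon and 0.5% for winter, saying “By 200 h both hands are consumed”.

The flask gives 18.5% for noon and 9.62% for winter, with noon ahead.

    partner + left-handed substrate → left-handed product (k = 0.0330 L mol⁻¹ min⁻¹)
    partner + right-handed substrate → right-handed product (k = 0.0140 L mol⁻¹ min⁻¹)
    left-handed substrate ⇌ achiral form (K = 0.100, k = 2.40 × 10⁻⁴ min⁻¹)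
    right-handed substrate ⇌ achiral form (K = 0.100, k = 2.40 × 10⁻⁴ min⁻¹)
    solid reagent ⇌ partner, rate k5*(cs5 - [partner]) while solid is left; crystals form when [partner] > cs5 (solubility = 0.0620 M, k = 0.00350 min⁻¹)

In winter at 24.3 h the left-handed substrate has a half-life of 12 h by the step to left-handed product, shorter than the 48.1 h of the forward step alone to achiral form. At 200 h winter holds 54.8% of the charge as left-handed product, more than the half charged as left-handed substrate. Read from the fractions remaining, s is 1.86 in noon at 50.0 h, against the 2.51 read in oak at 30.0 h, and 1.07 at 200 h in the neighbour with 0.26 M of solid reagent, whose excess stands at 21.7%.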